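I read this flask at 12 min, and from the run so far I want one thing: of the L that goes in a stretch of time, how much stays as J.

the same everywhere: L 0.47 M; Q 0.423 M; temperature −20 °C
- east: G 0.047 M; the very flask that is asked about, followed so far
- flask: G 0.0470 M; time 12 min

- east (time / min: J / %, L / %): 1.00: 8.5, 90.8; 2.00: 15.5, 82.4; 5.00: 24.0, 65.0; 12.0: 24.5, 47.0

(each reading ± 0.5 percentage points)

- Wednesday's: at 12 min raise the temperature by 25 K, then wait 4.0 min
- Thursday's: at 12 min take out 90% of the J then present, then wait 4.0 min
- Friday's: at 12 min add Q, 100% of the amount charged, then wait 4.0 min
- Monday's: change nothing and wait 4.0 min more

- J, in percent of the L first charged, at 12 min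
- what to do for the largest gain in J; "none" if nothing gains more than 2 percentage points (Wednesday's / Thursday's / Friday's / Monday's / none)
- J present, with what was taken out counted in, in percent of the L first charged, after Thursday's
- J present, with what was taken out counted in, in percent of the L first charged, after Friday's

- J that was removed still counts
- the earlier runs do not show what temperature does; that part of a forecast is a guess
- additions bring no volume worth counting

Dividing the J gained between two readings by the L lost between them makes time drop out, and for the last stretch this gives 0.0278. I call that ratio the keep; the usual term is instantaneous yield.

Now the run in slow motion. In the first stretch, from the charge to 1.00 min, the keep reads 0.924, so nearly all of the L lost is found as J, and J stands at just 8.5%. Between 2.00 min and 5.00 min it reads 0.489: half of the L lost now passes beyond J, so J is an intermediate and its loss is what begins to matter. From there to 12.0 min, L falls by 18 percentage points while J rises by 0.5 points, a step set against a scatter of 0.5 points per reading. Hardly any is kept, although 47.0% of the L remains. That step places no peak of J within the stretch, so I commit to the reading, 24.5%.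

A gain in J is the keep times the L lost. At the last pace, L loses 10 points in 4.0 min, so Monday's adds 0.29 points, under the 2 points that counts. Thursday's leaves J at 2.45%, less than at the first reading. As a rough estimate, I assume that the keep returns to its first value, that L holds its last pace and that nothing flows back to J, which gives 9.5 points more J. That makes 34.0% in my reckoning. Friday's needs a rate law for L with Q, and I leave that reckoning to the forecast. The earlier runs do not show what temperature does, so Wednesday's stays a guess.

The forecast gives 24.6% (23.9% to 25.3%), then 29% after Thursday's, lower than my estimate, and 32% after Friday's. It chooses Friday's, and of heating it says: “Wednesday is a guess, since heating may favour the loss”.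

    L + Q → J (k = 0.260 /M/min, Ea = 41.0 kJ/mol)
    Q + G → E (k = 0.260 /M/min, Ea = 38.0 kJ/mol)
    J ⇌ X (K = 2.90, k = 0.140 /min, Ea = 69.0 kJ/mol, ΔH = −81.0 kJ/mol)
    (constants at −20 °C)

This flask gives 25.0%, then 32.4% after Thursday's and 33.6% after Friday's, but the best choice is Wednesday's, with a gain of 41 points, larger than the 28.3% held as X at 12.0 min. In this flask at 12.0 min, J is made 0.837 times as fast as it is used, so the keep is −0.195, and Monday's brings −1.4 points. The neighbour flask charged with 1.2 M of L has 67.8% of its L left and 13.5% as J at 12.0 min, a keep from the charge of 0.419.

Readings and results are simulated on assumed constants; noise was put on by code.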